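## Retrosynthetic overview

1. Numbering: oxane O1, C2 (CMe2), C3 (CHBr), C4, C5, C6 (quaternary); cyclohexane C1' (on C6), C3' (Cl), C4' (Br, Me). Last disconnections: C4'–Br (HBr across a 4'-methylidene), the methylidene (from a 4'-ketone) and C3'–Cl (α-chlorination); C1' is defined when a chiral lithium amide tells apart the two α-CH2 groups of a 4-substituted cyclohexanone.
2. Key disconnection: C3–C4 and O1–C2 of the oxane in one operation from three components, the (R)-oxetane O1–C6–C5–C4, 2-methylprop-1-enylmagnesium bromide (C3=C2) and a Br+ donor; this is a two-atom ring expansion of a four-membered ring that is not in the target.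
3. Enabling feature: O1 and C4 stand 1,3 across C6–C5, the pattern of an oxetane, whose strain makes C4 (C6 being quaternary) an electrophile while the O1–C6 bond and the C6 configuration stay intact; C2 (gem-dimethyl, on O1) next to C3 (Br) is the Markovnikov pattern of bromonium capture on a 2-methylprop-1-enyl group.
4. C6 is set first, by catalytic asymmetric double methylene transfer (ketone → epoxide → oxetane) onto a methyl ketone that carries the cyclohexane ring as its 4-ketal.
5. Ring order: cyclohexane (bought, as ketal), oxetane (temporary), oxane (key step); the three cyclohexane stereocentres follow.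

Key step: step 3

Assumption: the senses of induction of the lanthanum–lithium binaphthoxide catalyst (step 2) and of the chiral lithium amide (step 5) are taken by analogy with simple alkyl methyl ketones and with 4-tert-butylcyclohexanone; should either run the other way, the mirror-image reagent is used and nothing else changes.

## Route

Step 1
Reactants: 1 1,4-dioxaspiro[4.5]decane-8-carboxylic acid
Product: 2 1-(1,4-dioxaspiro[4.5]decan-8-yl)ethan-1-one
Conditions: MeLi (2.2 equiv), Et2O, 0 °C → rt; inverse quench into ice-water
Reagents that add atoms: methyllithium, [Li]C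
Why: Carboxylic acid to methyl ketone with an organolithium: the second equivalent of MeLi adds to the lithium carboxylate to give a gem-dialkoxide that cannot over-add and collapses to the ketone only on aqueous quench, the dioxolane being inert to base and to the non-acidic work-up (no stereocentre).

Step 2
Reactants: 2 1-(1,4-dioxaspiro[4.5]decan-8-yl)ethan-1-one
Product: 4 (2R)-2-methyl-2-(1,4-dioxaspiro[4.5]decan-8-yl)oxetane, via epoxide 3 (not isolated)
Conditions: Me3S(O)I, NaH (ylide, 1.2 equiv), LaLi3(binaphthoxide)3 from enantiopure BINOL (5 mol%, antipode matched to the (S)-epoxide), (2,4,6-(MeO)3C6H2)3P=O (5 mol%), 5 Å MS, THF, rt; then more ylide (1.5 equiv) and catalyst (15 mol%), 45 °C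
Reagents that add atoms: trimethylsulfoxonium iodide, C[S+](C)(C)=O.[I-]
Why: Catalytic asymmetric Corey–Chaykovsky epoxidation followed in the same flask by ylide ring expansion of the epoxide: the heterobimetallic lanthanum–lithium aryloxide binds ketone and ylide together so that methylene is delivered to one face of the methyl ketone (methyl against the α-branched ring substituent sets C6), and a second ylide then attacks the epoxide CH2 and closes the oxetane by 4-exo-tet displacement of DMSO without touching C6, the matched catalyst being expected to raise the enantiomeric purity further in this second stage.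

Step 3
Reactants: 4 (2R)-2-methyl-2-(1,4-dioxaspiro[4.5]decan-8-yl)oxetane; 5 2-methylprop-1-en-1-ylmagnesium bromide
Product: 8 (3S,6R)-3-bromo-6-(1,4-dioxaspiro[4.5]decan-8-yl)-2,2,6-trimethyloxane, via bromomagnesium alkoxide 6 (not isolated), via alkenol 7 (not isolated)
Conditions: 5 (1.5 equiv), CuBr (10 mol%), THF, −20 °C → rt; then (CF3)2CHOH, THF distilled off; NBS (2.0 equiv), 4 Å MS, (CF3)2CHOH, 0 °C, dark
Reagents that add atoms: N-bromosuccinimide, BrN1C(=O)CCC1=O
Why: Ring strain lets the copper-catalysed alkenyl Grignard reagent open the oxetane by SN2 attack at its only unhindered carbon, C4, which forms C3–C4 and leaves the O1–C6 bond and the C6 configuration untouched; hexafluoroisopropanol then frees alkenol 7, and NBS turns its trisubstituted alkene into a bromonium ion that the tertiary hydroxyl captures at C2, forming O1–C2 and C3–Br by anti addition. The closest known reaction types are the cuprate-type opening of oxetanes at the less substituted carbon and the NBS/hexafluoroisopropanol bromoetherification of bishomoallylic tertiary alcohols to 3-bromo-2,2-dimethyloxanes. The oxetane is opened and the oxane is closed in the 6-endo-trig (Markovnikov) mode, the ionising solvent placing the positive charge on the tertiary C2 rather than allowing 5-exo attack at C3. The new stereocentre C3 is controlled by C6 through a chair transition state in which bromine is equatorial and the bulky spiroketal-cyclohexyl group on C6 is equatorial, the C6 methyl taking the axial site beside the axial C2 methyl; since either alkene face can accept Br+, the choice is made in this ring-closing transition state and should favour the 3,6-trans (3S,6R) isomer. The step needs C4-over-C6 attack on the oxetane (secured by the quaternary C6), 6-endo over 5-exo closure (secured by the gem-dimethyl terminus and the solvent) and the facial selectivity just described; the excess of NBS keeps the bromide brought in with 5 oxidised so that it does not compete as a nucleophile.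

Step 4
Reactants: 8 (3S,6R)-3-bromo-6-(1,4-dioxaspiro[4.5]decan-8-yl)-2,2,6-trimethyloxane
Product: 9 4-[(2R,5S)-5-bromo-2,6,6-trimethyloxan-2-yl]cyclohexan-1-one
Conditions: 1 M aq. HCl, THF, rt
Reagents that add atoms: water, O
Why: Acid-catalysed hydrolysis of the dioxolane ketal, to which the secondary bromide and the hindered dialkyl ether of the oxane are inert at room temperature (no stereocentre affected).

Step 5
Reactants: 9 4-[(2R,5S)-5-bromo-2,6,6-trimethyloxan-2-yl]cyclohexan-1-one
Product: 10 trimethyl({(4R)-4-[(2R,5S)-5-bromo-2,6,6-trimethyloxan-2-yl]cyclohex-1-en-1-yl}oxy)silane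
Conditions: lithium bis[(S)-1-phenylethyl]amide (1.2 equiv, from the amine and nBuLi), Me3SiCl (5 equiv, present during deprotonation), THF, −78 °C
Reagents that add atoms: chlorotrimethylsilane, C[Si](C)(C)Cl
Why: Diastereotopic-group-selective deprotonation with a C2-symmetric chiral lithium amide under internal silyl quench: the oxane substituent locks the chair as tert-butyl does in the parent case, the base removes one of the two axial α-hydrogens, and the side on which the enol double bond is placed (toward C3') defines C1' as R under reagent control, while the low temperature leaves the secondary bromide untouched.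

Step 6
Reactants: 10 trimethyl({(4R)-4-[(2R,5S)-5-bromo-2,6,6-trimethyloxan-2-yl]cyclohex-1-en-1-yl}oxy)silane
Product: 11 (2S,4R)-4-[(2R,5S)-5-bromo-2,6,6-trimethyloxan-2-yl]-2-chlorocyclohexan-1-one
Conditions: NCS (1.05 equiv), CH2Cl2, −20 → 0 °C; neutral aqueous work-up
Reagents that add atoms: N-chlorosuccinimide, ClN1C(=O)CCC1=O
Why: Electrophilic α-chlorination of a silyl enol ether, regiospecific for C3': chlorine is delivered along the axial trajectory of the half-chair that keeps the C1' substituent equatorial, which gives the 3'-axial chloride trans to C1' (S), the arrangement also favoured for α-chlorocyclohexanones by dipole minimisation, and neutral conditions avoid epimerisation.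

Step 7
Reactants: 11 (2S,4R)-4-[(2R,5S)-5-bromo-2,6,6-trimethyloxan-2-yl]-2-chlorocyclohexan-1-one
Product: 12 (3S,6R)-3-bromo-6-[(1R,3S)-3-chloro-4-methylidenecyclohexyl]-2,2,6-trimethyloxane
Conditions: Tebbe reagent Cp2Ti(μ-CH2)(μ-Cl)AlMe2 (1.3 equiv), pyridine (cat.), THF/toluene, −40 → 0 °C
Reagents that add atoms: Tebbe reagent, C[Al-]1(C)C[Ti]([Cl+]1)(C1C=CC=C1)C1C=CC=C1
Why: Tebbe olefination (titanium methylidene, oxatitanacyclobutane) converts the ketone into the exocyclic alkene under non-basic conditions, so the enolisable, epimerisable C3' chloride is preserved (no new stereocentre; the allylic chlorine stays axial, which also relieves A(1,3) strain).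

Step 8
Reactants: 12 (3S,6R)-3-bromo-6-[(1R,3S)-3-chloro-4-methylidenecyclohexyl]-2,2,6-trimethyloxane
Product: 13 (3S,6R)-3-bromo-6-[(1R,3S,4S)-4-bromo-3-chloro-4-methylcyclohexyl]-2,2,6-trimethyloxane (deoxy isocaespitol)
Conditions: anhydrous HBr (3 equiv, CH2Cl2 solution), CH2Cl2, −78 °C; cold aq. NaHCO3 quench
Reagents that add atoms: hydrogen bromide, Br
Why: Polar Markovnikov hydrobromination: protonation of the exocyclic CH2 gives the tertiary C4' cation, which the antiperiplanar axial C3' chlorine bridges as a chloronium ion, so bromide can only open it at the tertiary carbon from the opposite face (trans-diaxial opening, Fürst–Plattner), placing bromine axial and cis to the C1' substituent with methyl equatorial (C4' S); at −78 °C the hindered oxane oxygen is only reversibly protonated and the ring should survive.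

## Compound list

1 | 1,4-dioxaspiro[4.5]decane-8-carboxylic acid | OC(=O)C1CCC2(CC1)OCCO2 | starting material
2 | 1-(1,4-dioxaspiro[4.5]decan-8-yl)ethan-1-one | CC(=O)C1CCC2(CC1)OCCO2 | intermediate
3 | (2S)-2-methyl-2-(1,4-dioxaspiro[4.5]decan-8-yl)oxirane | O1[C@@](C)(C2CCC3(CC2)OCCO3)C1 | intermediate
4 | (2R)-2-methyl-2-(1,4-dioxaspiro[4.5]decan-8-yl)oxetane | O1[C@@](C)(C2CCC3(CC2)OCCO3)CC1 | intermediate
5 | 2-methylprop-1-en-1-ylmagnesium bromide | CC(C)=C[Mg]Br | starting material
6 | bromomagnesium (2R)-2-(1,4-dioxaspiro[4.5]decan-8-yl)-6-methylhept-5-en-2-olate | Br[Mg]O[C@@](C)(C1CCC2(CC1)OCCO2)CCC=C(C)C | intermediate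
7 | (2R)-2-(1,4-dioxaspiro[4.5]decan-8-yl)-6-methylhept-5-en-2-ol | O[C@@](C)(C1CCC2(CC1)OCCO2)CCC=C(C)C | intermediate
8 | (3S,6R)-3-bromo-6-(1,4-dioxaspiro[4.5]decan-8-yl)-2,2,6-trimethyloxane | CC1(C)O[C@@](C)(C2CCC3(CC2)OCCO3)CC[C@@H]1Br | intermediate
9 | 4-[(2R,5S)-5-bromo-2,6,6-trimethyloxan-2-yl]cyclohexan-1-one | CC1(C)O[C@@](C)(C2CCC(=O)CC2)CC[C@@H]1Br | intermediate
10 | trimethyl({(4R)-4-[(2R,5S)-5-bromo-2,6,6-trimethyloxan-2-yl]cyclohex-1-en-1-yl}oxy)silane | CC1(C)O[C@@](C)([C@@H]2CCC(O[Si](C)(C)C)=CC2)CC[C@@H]1Br | intermediate
11 | (2S,4R)-4-[(2R,5S)-5-bromo-2,6,6-trimethyloxan-2-yl]-2-chlorocyclohexan-1-one | CC1(C)O[C@@](C)([C@@H]2CCC(=O)[C@@H](Cl)C2)CC[C@@H]1Br | intermediate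
12 | (3S,6R)-3-bromo-6-[(1R,3S)-3-chloro-4-methylidenecyclohexyl]-2,2,6-trimethyloxane | CC1(C)O[C@@](C)([C@@H]2CCC(=C)[C@@H](Cl)C2)CC[C@@H]1Br | intermediate
13 | (3S,6R)-3-bromo-6-[(1R,3S,4S)-4-bromo-3-chloro-4-methylcyclohexyl]-2,2,6-trimethyloxane (deoxy isocaespitol) | CC1(C)O[C@@](C)([C@@H]2CC[C@](C)(Br)[C@@H](Cl)C2)CC[C@@H]1Br | target

## Step count and risks

Total step count: 8. Longest linear sequence: 8 steps (1 → 13); compound 5 is purchased.

Steps most likely to fail:

Step 3. What may go wrong: partial 5-exo capture of the bromonium ion at C3, weak facial discrimination in the ring-closing transition state (C3 epimer), and interception of the bromonium ion by bromide. The fallback sets out from alkenol 7, isolated by aqueous work-up after the Grignard stage, and returns at 8; it fixes C3 by reagent control before the ring is closed. Shi epoxidation of 7 (D-fructose-derived ketone, KHSO5, K2CO3 buffer, MeCN/dimethoxymethane/H2O, 0 °C) should give, by the spiro transition-state model, (2R)-2-(1,4-dioxaspiro[4.5]decan-8-yl)-4-[(2R)-3,3-dimethyloxiran-2-yl]butan-2-ol F1. Li2NiBr4 in THF at 0 °C should open the epoxide at its secondary carbon with inversion to give (2R,5S)-5-bromo-2-(1,4-dioxaspiro[4.5]decan-8-yl)-6-methylheptane-2,6-diol F2. Catalytic camphorsulfonic acid in CH2Cl2/(CF3)2CHOH at 0 °C should then ionise the bromine-flanked tertiary carbinol with anchimeric assistance by the anti bromine, and the C6 hydroxyl opens the configurationally defined bromonium ion at C2, with C3 retained, to give 8. The preference for attack at the tertiary carbon remains that of the main route.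

Step 5. What may go wrong: insufficient discrimination between the two α-CH2 groups by the chiral base, or enolate equilibration before silylation, which would erode the configuration at C1'. The fallback sets out from 9 and returns at 11, replacing asymmetric deprotonation by enamine catalysis. A C2-symmetric 2,5-diphenylpyrrolidine (the antipode matched to C1' R, 10–20 mol%) with NCS in CH2Cl2 should select the α-carbon and chlorinate it in one event. No compound outside the list is made (F0), and steps 5 and 6 are merged.

Step 8. What may go wrong: acid-induced opening of the di-tertiary oxane ether, or ionisation and transposition of the allylic chloride before the alkene is protonated. The fallback sets out from 12 and returns at 13, leaving the polar manifold for a neutral radical one. Hydrogen-atom-transfer hydrobromination (Co(acac)2, tBuOOH, Et3SiH, TsBr, nPrOH, rt) delivers a hydrogen atom to the CH2 terminus. The tertiary C4' radical, whose β-C–Cl bond is too strong to fragment at a competitive rate, should abstract bromine from TsBr along the axial direction anti to the C3' chlorine. No compound outside the list is made (F0).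

## Further compounds

F1 | step 3 | (2R)-2-(1,4-dioxaspiro[4.5]decan-8-yl)-4-[(2R)-3,3-dimethyloxiran-2-yl]butan-2-ol | O[C@@](C)(C1CCC2(CC1)OCCO2)CC[C@@H]1C(C)(C)O1
F2 | step 3 | (2R,5S)-5-bromo-2-(1,4-dioxaspiro[4.5]decan-8-yl)-6-methylheptane-2,6-diol | O[C@@](C)(C1CCC2(CC1)OCCO2)CC[C@@H](C(C)(C)O)Br
F0 | step 5 | none | none
F0 | step 8 | none | none
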